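**Retrosynthetic overview**

1. Target ⇒ bis(α-aryloxy ketone), whose chelation-controlled reduction sets both carbinol centres ⇒ meso-bisphenol oxolane + 2 × (R)-2-chloro-1-(3,4-dimethoxyphenyl)propan-1-one (double SN2 with inversion; the chloroketone comes from catechol and (R)-2-chloropropanoyl chloride).
2. Meso-bisphenol ⇒ cis-3,4-dimethyl oxolane (thermodynamic C2/C5 epimerisation, desilylation) ⇒ 2,5-diaryl-3,4-dimethyl-2,5-dihydrofuran (syn hydrogenation).
3. Key step: the dihydrofuran ⇒ ring expansion (ionic 1,3-oxygen shift, three- to five-membered ring) of a vinyl oxirane made in the same flask by mono-epoxidation of the (1E,3E)-1,4-diaryl-2,3-dimethylbutadiene.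
4. Diene ⇒ twofold Heck arylation of 2,3-dimethylbuta-1,3-diene with a silyl-protected 4-bromoguaiacol (catechol: mono-methylation, para-bromination, silylation).
5. Ring order: the four benzene rings are bought as catechol; the transient oxirane is formed first and expanded to the dihydrofuran, which is then saturated to the oxolane, the only ring built.

Assumption: intermediates 8 and 9 are carried as C2/C5 epimer mixtures (these centres are equilibrated in step 7), so those two centres are left undefined in their SMILES, and racemic 7 is drawn as one enantiomer.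

**Route**

Step 1
Reactants: 1 catechol
Product: 2 guaiacol (2-methoxyphenol)
Conditions: MeI (1.0 equiv), K2CO3 (1.0 equiv), acetone, 56 °C
Reagents that add atoms: iodomethane, CI
Why: Williamson O-methylation with limiting base and electrophile stops largely at the mono-ether because guaiacol is less acidic than catechol; residual catechol and veratrole are removed by extraction; no stereocentre.

Step 2
Reactants: 2 guaiacol
Product: 3 4-bromo-2-methoxyphenol
Conditions: NBS (1.0 equiv), MeCN, 0 °C
Reagents that add atoms: N-bromosuccinimide, O=C1CCC(=O)N1Br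
Why: Electrophilic aromatic bromination goes para to the free hydroxyl, the stronger director, which places bromine meta to the methoxy group as the target needs.

Step 3
Reactants: 3 4-bromo-2-methoxyphenol
Product: 4 (4-bromo-2-methoxyphenoxy)tri(propan-2-yl)silane
Conditions: TIPSCl, imidazole, DMF, 23 °C
Reagents that add atoms: chlorotri(propan-2-yl)silane, CC(C)[Si](Cl)(C(C)C)C(C)C
Why: Imidazole-promoted silylation gives a robust aryl silyl ether that survives base, oxidant, Lewis acid and hydrogenation yet keeps the ring electron-rich for the later cationic steps.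

Step 4
Reactants: 4 (4-bromo-2-methoxyphenoxy)tri(propan-2-yl)silane (2.2 equiv); 5 2,3-dimethylbuta-1,3-diene
Product: 6 (1E,3E)-1,4-bis[3-methoxy-4-(triisopropylsilyloxy)phenyl]-2,3-dimethylbuta-1,3-diene
Conditions: Pd2(dba)3 (2.5 mol %), [HP(t-Bu)3]BF4 (10 mol %), Cy2NMe, 1,4-dioxane, 90 °C, sealed tube
Reagents that add atoms: none
Why: Twofold Mizoroki–Heck arylation occurs at the two unhindered CH2 termini, and β-hydride elimination towards the benzylic hydrogen gives the conjugated diene with each aryl cis to the smaller methyl group (E,E).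

Step 5
Reactants: 6 (1E,3E)-diene
Product: 8 2,5-bis[3-methoxy-4-(triisopropylsilyloxy)phenyl]-3,4-dimethyl-2,5-dihydrofuran (cis/trans mixture at C2/C5), via trans-vinyl oxirane 7 (not isolated)
Conditions: DMDO (0.95 equiv, acetone), CH2Cl2, −40 °C; volatiles off at −20 °C; Cu(hfacac)2 (copper bis(hexafluoroacetylacetonate), 5 mol %), toluene, 0 → 40 °C
Reagents that add atoms: dimethyldioxirane, CC1(C)OO1
Why: Proposed new method: a one-flask formal [4+1] oxygen-atom annulation of a 1,3-diene, in which DMDO epoxidises one electron-rich trisubstituted alkene (the allylic oxygen then deactivates the second alkene, favouring mono-epoxidation) and the Lewis-acidic divalent copper complex ionises the tertiary allylic C–O bond of labile oxirane 7 to a 1-aryl-allyl cation/copper alkoxide ion pair that closes at the benzylic terminus (stepwise ionic 1,3-oxygen shift, three- to five-membered ring expansion, not pericyclic), this allyl cation being better stabilised than the simple benzylic cation that would lead to Meinwald rearrangement; C2 and C5 form as a cis/trans mixture that converges in steps 6 and 7; the closest known reaction type is the Cu(hfacac)2-catalysed ring expansion of isolated, simple vinyl oxiranes to 2,5-dihydrofurans, not yet shown for fully substituted 1,4-diaryl vinyl oxiranes generated in situ from a diene.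

Step 6
Reactants: 8 2,5-dihydrofuran (cis/trans mixture)
Product: 9 2,5-bis[3-methoxy-4-(triisopropylsilyloxy)phenyl]-3,4-cis-dimethyloxolane (epimer mixture at C2/C5)
Conditions: H2 (30 bar), [Ir(cod)(PCy3)(py)]PF6 (5 mol %), CH2Cl2, 23 °C
Reagents that add atoms: none
Why: Homogeneous iridium-catalysed hydrogenation of the tetrasubstituted alkene delivers both hydrogens to one face (syn addition), so C3 and C4 are set cis whichever face is used, and it does not hydrogenolyse the benzylic C–O bonds.

Step 7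
Reactants: 9 3,4-cis-dimethyloxolane (epimer mixture)
Product: 11 meso-bisphenol 4,4'-[(2S,3S,4R,5R)-3,4-dimethyloxolane-2,5-diyl]bis(2-methoxyphenol), via epimerised bis-silyl ether 10 (not isolated)
Conditions: BF3·OEt2 (30 mol %), CH2Cl2, −20 → 0 °C; NaHCO3 wash; crude with Bu4NF, AcOH, THF, 0 → 23 °C
Reagents that add atoms: none
Why: Lewis-acid benzylic epimerisation (reversible C–O ionisation to the para-oxygen-stabilised cation and reclosure) funnels all C2/C5 epimers to the thermodynamic 2,3-trans-3,4-cis-4,5-trans isomer with each aryl trans to its neighbouring methyl, and fluoride desilylation then frees both phenols.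

Step 8
Reactants: 1 catechol
Product: 12 veratrole (1,2-dimethoxybenzene)
Conditions: MeI (2.5 equiv), K2CO3, acetone, 56 °C
Reagents that add atoms: iodomethane, CI
Why: Exhaustive Williamson O-methylation of both phenols.

Step 9
Reactants: 12 veratrole; 13 (R)-2-chloropropanoyl chloride
Product: 14 (R)-2-chloro-1-(3,4-dimethoxyphenyl)propan-1-one
Conditions: AlCl3 (1.2 equiv), CH2Cl2, −10 → 0 °C
Reagents that add atoms: none
Why: Friedel–Crafts acylation goes para to a methoxy group, and the α-chloro stereocentre is not involved in bond formation and is carried over from the chiral-pool acid chloride at low temperature.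

Step 10
Reactants: 11 meso-bisphenol; 14 (R)-chloroketone (2.4 equiv, added slowly)
Product: 15 bis-ketone (2S,2'S)-2,2'-{[(2S,3S,4R,5R)-3,4-dimethyloxolane-2,5-diyl]bis[(2-methoxy-4,1-phenylene)oxy]}bis[1-(3,4-dimethoxyphenyl)propan-1-one]
Conditions: Cs2CO3, MeCN, 0 → 23 °C
Reagents that add atoms: none
Why: Double Williamson SN2 on the activated α-chloro ketone proceeds with inversion (R to S at each ether carbon), CsCl precipitates from MeCN so chloride-induced racemisation is limited, and the meso core gives a single diastereomer.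

Step 11
Reactants: 15 bis-ketone
Product: 16 target, (1R,2S)-1-(3,4-dimethoxyphenyl)-2-{4-[(2S,3S,4R,5R)-5-(4-{[(1R,2S)-1-(3,4-dimethoxyphenyl)-1-hydroxypropan-2-yl]oxy}-3-methoxyphenyl)-3,4-dimethyloxolan-2-yl]-2-methoxyphenoxy}propan-1-ol
Conditions: Zn(BH4)2, Et2O/CH2Cl2, −30 → 0 °C; aq. NH4Cl
Reagents that add atoms: none
Why: Chelation-controlled (Cram-chelate) hydride reduction, in which zinc bridges the carbonyl and the α-aryloxy/ortho-methoxy oxygens and hydride enters anti to the methyl group, gives the erythro (1R,2S) carbinol at both ends.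

**Compound list**

1 | catechol (benzene-1,2-diol) | Oc1ccccc1O | starting material
2 | guaiacol (2-methoxyphenol) | COc1ccccc1O | intermediate
3 | 4-bromo-2-methoxyphenol | COc1cc(Br)ccc1O | intermediate
4 | (4-bromo-2-methoxyphenoxy)tri(propan-2-yl)silane | COc1cc(Br)ccc1O[Si](C(C)C)(C(C)C)C(C)C | intermediate
5 | 2,3-dimethylbuta-1,3-diene | CC(=C)C(C)=C | starting material
6 | (1E,3E)-1,4-bis[3-methoxy-4-(triisopropylsilyloxy)phenyl]-2,3-dimethylbuta-1,3-diene | COc1cc(/C=C(C)/C(C)=C/c2ccc(O[Si](C(C)C)(C(C)C)C(C)C)c(OC)c2)ccc1O[Si](C(C)C)(C(C)C)C(C)C | intermediate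
7 | rac-(2R,3R)-2-aryl-3-methyl-3-[(1E)-1-arylprop-1-en-2-yl]oxirane, aryl = 3-methoxy-4-(triisopropylsilyloxy)phenyl (aryl and alkenyl trans) | O1[C@H](c2ccc(O[Si](C(C)C)(C(C)C)C(C)C)c(OC)c2)[C@@]1(C)/C(C)=C/c1ccc(O[Si](C(C)C)(C(C)C)C(C)C)c(OC)c1 | intermediate
8 | 2,5-bis[3-methoxy-4-(triisopropylsilyloxy)phenyl]-3,4-dimethyl-2,5-dihydrofuran (cis/trans mixture at C2/C5) | COc1cc(C2OC(c3ccc(O[Si](C(C)C)(C(C)C)C(C)C)c(OC)c3)C(C)=C2C)ccc1O[Si](C(C)C)(C(C)C)C(C)C | intermediate
9 | 2,5-bis[3-methoxy-4-(triisopropylsilyloxy)phenyl]-3,4-cis-dimethyloxolane (epimer mixture at C2/C5) | COc1cc(C2OC(c3ccc(O[Si](C(C)C)(C(C)C)C(C)C)c(OC)c3)[C@H](C)[C@@H]2C)ccc1O[Si](C(C)C)(C(C)C)C(C)C | intermediate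
10 | meso-(2S,3S,4R,5R)-2,5-bis[3-methoxy-4-(triisopropylsilyloxy)phenyl]-3,4-dimethyloxolane (2,3-trans-3,4-cis-4,5-trans) | COc1cc([C@H]2O[C@@H](c3ccc(O[Si](C(C)C)(C(C)C)C(C)C)c(OC)c3)[C@H](C)[C@@H]2C)ccc1O[Si](C(C)C)(C(C)C)C(C)C | intermediate
11 | meso-4,4'-[(2S,3S,4R,5R)-3,4-dimethyloxolane-2,5-diyl]bis(2-methoxyphenol) | COc1cc([C@H]2O[C@@H](c3ccc(O)c(OC)c3)[C@H](C)[C@@H]2C)ccc1O | intermediate
12 | veratrole (1,2-dimethoxybenzene) | COc1ccccc1OC | intermediate
13 | (R)-2-chloropropanoyl chloride | C[C@@H](Cl)C(Cl)=O | starting material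
14 | (R)-2-chloro-1-(3,4-dimethoxyphenyl)propan-1-one | C[C@@H](Cl)C(=O)c1ccc(OC)c(OC)c1 | intermediate
15 | (2S,2'S)-2,2'-{[(2S,3S,4R,5R)-3,4-dimethyloxolane-2,5-diyl]bis[(2-methoxy-4,1-phenylene)oxy]}bis[1-(3,4-dimethoxyphenyl)propan-1-one] | COc1ccc(C(=O)[C@H](C)Oc2ccc([C@H]3O[C@@H](c4ccc(O[C@@H](C)C(=O)c5ccc(OC)c(OC)c5)c(OC)c4)[C@H](C)[C@@H]3C)cc2OC)cc1OC | intermediate
16 | (1R,2S)-1-(3,4-dimethoxyphenyl)-2-{4-[(2S,3S,4R,5R)-5-(4-{[(1R,2S)-1-(3,4-dimethoxyphenyl)-1-hydroxypropan-2-yl]oxy}-3-methoxyphenyl)-3,4-dimethyloxolan-2-yl]-2-methoxyphenoxy}propan-1-ol | COc1ccc([C@@H](O)[C@H](C)Oc2ccc([C@H]3O[C@@H](c4ccc(O[C@@H](C)[C@H](O)c5ccc(OC)c(OC)c5)c(OC)c4)[C@H](C)[C@@H]3C)cc2OC)cc1OC | target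

**Step count and risks**

Total steps: 11. Longest linear sequence: 9 (steps 1, 2, 3, 4, 5, 6, 7, 10, 11).

Three steps most likely to fail:

Step 5 (the proposed new step). The oxirane may undergo Meinwald rearrangement or proton loss instead of ring expansion, and mono-epoxidation may be unselective. The fallback uses known chemistry and sets out from diene 6. Dye-sensitised photooxygenation (O2, tetraphenylporphyrin, visible light, CH2Cl2, −30 °C) adds singlet oxygen across the s-cis diene to give the endoperoxide cis-3,6-bis[3-methoxy-4-(triisopropylsilyloxy)phenyl]-4,5-dimethyl-3,6-dihydro-1,2-dioxine F3. Thiourea in MeOH/CH2Cl2 cleaves the O–O bond to the enediol meso-(2Z)-1,4-bis[3-methoxy-4-(triisopropylsilyloxy)phenyl]-2,3-dimethylbut-2-ene-1,4-diol F4. Catalytic camphorsulfonic acid in CH2Cl2 at 0 °C then cyclodehydrates the bis-allylic diol, and the route is rejoined at dihydrofuran 8.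

Step 4. The second arylation may stall, or β-hydride elimination may go towards a methyl group and give exo-methylene isomers. The fallback sets out from aryl bromide 4. Sonogashira coupling with propyne (PdCl2(PPh3)2, CuI, Et3N, THF, 23 °C) gives the alkyne [2-methoxy-4-(prop-1-yn-1-yl)phenoxy]tri(propan-2-yl)silane F1. Reductive dimerisation with Cp2ZrCl2/n-BuLi (2 equiv) in THF, −78 → 23 °C, places both aryl groups next to zirconium and gives the metallacycle 1,1-bis(cyclopentadienyl)-3,4-dimethyl-2,5-bis[3-methoxy-4-(triisopropylsilyloxy)phenyl]zirconacyclopenta-2,4-diene F2 (cyclopentadienyl rings drawn σ-bonded in its SMILES). Protonolysis with dilute HCl at 0 °C retains the alkene geometry and returns to the route at diene 6.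

Step 6. The hindered tetrasubstituted alkene may resist the iridium catalyst, or isomerise to the enol ether and erode the cis-dimethyl relationship. The fallback sets out from dihydrofuran 8. Dehydrogenation with DDQ (1,4-dioxane, 23 °C) gives the stable furan 2,5-bis[3-methoxy-4-(triisopropylsilyloxy)phenyl]-3,4-dimethylfuran F5. Heterogeneous hydrogenation (H2 4 bar, Pd/C, EtOAc) then adds all four hydrogens from one face to give the all-cis oxolane, which is one of the C2/C5 epimers that make up 9, so the route is rejoined at 9.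

**Further compounds**

F1 | step 4 | [2-methoxy-4-(prop-1-yn-1-yl)phenoxy]tri(propan-2-yl)silane | CC#Cc1ccc(O[Si](C(C)C)(C(C)C)C(C)C)c(OC)c1
F2 | step 4 | 1,1-bis(cyclopentadienyl)-3,4-dimethyl-2,5-bis[3-methoxy-4-(triisopropylsilyloxy)phenyl]zirconacyclopenta-2,4-diene | CC1=C(c2ccc(O[Si](C(C)C)(C(C)C)C(C)C)c(OC)c2)[Zr](C2C=CC=C2)(C2C=CC=C2)C(c2ccc(O[Si](C(C)C)(C(C)C)C(C)C)c(OC)c2)=C1C
F3 | step 5 | cis-3,6-bis[3-methoxy-4-(triisopropylsilyloxy)phenyl]-4,5-dimethyl-3,6-dihydro-1,2-dioxine | CC1=C(C)[C@H](c2ccc(O[Si](C(C)C)(C(C)C)C(C)C)c(OC)c2)OO[C@@H]1c1ccc(O[Si](C(C)C)(C(C)C)C(C)C)c(OC)c1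
F4 | step 5 | meso-(2Z)-1,4-bis[3-methoxy-4-(triisopropylsilyloxy)phenyl]-2,3-dimethylbut-2-ene-1,4-diol | C/C(=C(\C)[C@H](c1ccc(O[Si](C(C)C)(C(C)C)C(C)C)c(OC)c1)O)[C@H](O)c1ccc(O[Si](C(C)C)(C(C)C)C(C)C)c(OC)c1
F5 | step 6 | 2,5-bis[3-methoxy-4-(triisopropylsilyloxy)phenyl]-3,4-dimethylfuran | Cc1c(-c2ccc(O[Si](C(C)C)(C(C)C)C(C)C)c(OC)c2)oc(-c2ccc(O[Si](C(C)C)(C(C)C)C(C)C)c(OC)c2)c1C
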